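**Plan**
- Retrosynthetic cuts, in order: the formyl C=O (back to the CH3 of an isopropenyl group), the tiglate O–C(=O) bond, the side-chain carbinol C–H (back to the aryl methyl ketone, masked as a dioxolane), and the C3–OAc bond (back, with inversion, to the cis C3 alcohol).
- Enabling feature: in dihydrofuran ring B the carbinol carbon C3 is bonded to C2. C2 bears both the aryl ether oxygen O1 and a 1,1-disubstituted alkene, so HO–C3–C2–C(=CH2) is a homoallylic alcohol, the retron of a [2,3]-Wittig shift.
- Cutting C2–C3 and tying the C3 oxygen to the alkene CH2 expands ring B to an eight-membered (Z)-enol ether, a 4H,6H-1,5-benzodioxocine. This is traced through its exocyclic-methylene isomer and two allylic C–O cuts to a salicyl alcohol and 3-chloro-2-(chloromethyl)prop-1-ene.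
- Forward: arene ring A is bought, the eight-membered ring is closed by two Williamson etherifications, the alkene is moved next to O1, and the ring contraction makes ring B. The side chain and the enal are finished last.
- Stereochemistry: C3 comes from enantiotopic benzylic deprotonation by s-BuLi/(−)-sparteine, and C2 is relayed from C3 by the cis-fused transannular transition state. C3 is then corrected by Mitsunobu inversion, the side-chain (R) centre comes from catalyst-controlled transfer hydrogenation, and the E alkene comes from tiglic acid.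

Key step: step 6

Assumption: s-BuLi/(−)-sparteine is taken to remove the pro-S hydrogen of the benzylic OCH2 group, as it does in other O–CH2 deprotonations. If the sense proves opposite, commercially available (+)-sparteine takes its place and nothing else changes.

Step 1
Reactants: 1 methyl 5-acetyl-2-hydroxybenzoate (methyl 5-acetylsalicylate)
Product: 2 methyl 2-hydroxy-5-(2-methyl-1,3-dioxolan-2-yl)benzoate
Conditions: HOCH2CH2OH, p-TsOH (cat.), toluene, Dean–Stark, 110 °C; Et3N quench
Reagents that add atoms: ethylene glycol, OCCO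
Why: Acid-catalysed ketalisation driven by azeotropic removal of water masks the ketone until step 8, and any glycol transesterification of the hydrogen-bonded salicylate is harmless because step 2 reduces either ester to the same alcohol.

Step 2
Reactants: 2 methyl 2-hydroxy-5-(2-methyl-1,3-dioxolan-2-yl)benzoate
Product: 3 2-(hydroxymethyl)-4-(2-methyl-1,3-dioxolan-2-yl)phenol
Conditions: LiAlH4, THF, 0 → 25 °C; aq. KNaC4H4O6 (tartrate) work-up
Reagents that add atoms: none
Why: Hydride reduction of the aryl ester (after deprotonation of the phenol) should give the salicyl alcohol, the ketal being inert to LiAlH4 and spared by the near-neutral work-up.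

Step 3
Reactants: 3 2-(hydroxymethyl)-4-(2-methyl-1,3-dioxolan-2-yl)phenol; 4 3-chloro-2-(chloromethyl)prop-1-ene
Product: 5 [2-{[2-(chloromethyl)prop-2-en-1-yl]oxy}-5-(2-methyl-1,3-dioxolan-2-yl)phenyl]methanol
Conditions: 4 (excess), K2CO3, acetone, 56 °C
Reagents that add atoms: none
Why: Williamson etherification in which carbonate ionises only the phenol and not the benzylic alcohol, while the excess of the symmetrical bis-allylic chloride keeps the second C–Cl bond unreacted.

Step 4
Reactants: 5 [2-{[2-(chloromethyl)prop-2-en-1-yl]oxy}-5-(2-methyl-1,3-dioxolan-2-yl)phenyl]methanol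
Product: 6 3-methylidene-8-(2-methyl-1,3-dioxolan-2-yl)-3,4-dihydro-2H,6H-1,5-benzodioxocine
Conditions: NaH, THF, slow addition at high dilution, 66 °C
Reagents that add atoms: none
Why: Intramolecular Williamson etherification (8-exo-tet) in which direct and allylically transposed displacement give the same product, and the arene, the sp2 carbon and the two ring oxygens remove most of the transannular strain that usually slows eight-membered ring closure.

Step 5
Reactants: 6 3-methylidene-8-(2-methyl-1,3-dioxolan-2-yl)-3,4-dihydro-2H,6H-1,5-benzodioxocine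
Product: 7 (Z)-3-methyl-8-(2-methyl-1,3-dioxolan-2-yl)-4H,6H-1,5-benzodioxocine
Conditions: KOtBu (cat.), DMSO, 25–40 °C
Reagents that add atoms: none
Why: Base-mediated prototropic isomerisation of an allyl aryl ether to an enol ether, in which the ArO–CH2 allylic hydrogens are kinetically more acidic than those on the alkyl-O–CH2 side, reprotonation at the exocyclic carbon gives the aryl enol ether, and the eight-membered ring allows only the ring-cis (Z) geometry.

Step 6
Reactants: 7 (Z)-3-methyl-8-(2-methyl-1,3-dioxolan-2-yl)-4H,6H-1,5-benzodioxocine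
Product: 10 cis-(2S,3S)-2-isopropenyl-5-(2-methyl-1,3-dioxolan-2-yl)-2,3-dihydrobenzofuran-3-ol, via 6-lithiobenzodioxocine 8 (not isolated), via lithium 3-alkoxide 9 (not isolated)
Conditions: s-BuLi, (−)-sparteine, Et2O, −78 °C; aq. NH4Cl
Reagents that add atoms: none
Why: Proposed new method: the s-BuLi/(−)-sparteine complex, precoordinated to O5, should remove the outward-pointing pro-S hydrogen of the benzylic OCH2 group (C6) to give 8, whose carbanion lobe then attacks the enol-ether carbon C2 across the ring, with inversion at the lithium-bearing carbon, while the allylic C4–O5 bond breaks; this suprafacial six-electron [2,3]-sigmatropic (Wittig) shift forms the C2–C3 bond of the benzofuran, turns O5 into the C3 alkoxide of 9 and uncovers the isopropenyl group. The closest known reaction types are the ring-contracting transannular [2,3]-Wittig rearrangements of nine-, thirteen- and seventeen-membered cyclic allylic ethers and the enantioselective [2,3]-Wittig rearrangement of acyclic allyl benzyl ethers with alkyllithium–chiral diamine complexes; an eight-membered ring and an aryloxy-bearing alkene terminus are the untested elements. Ring B closes in the 5-exo-trig mode, C6 and C2 being 1,5-related along both arcs of the eight-membered ring, so that the transition state is a pair of five-membered rings sharing the forming bond. C3 is controlled by the chiral base complex (choice of the enantiotopic hydrogen followed by inversion), and C2 is controlled by C3, because that bicyclic transition state can only be cis-fused on the ring-cis alkene and therefore puts oxygen and isopropenyl on the same face, (2S,3S). The step needs site selectivity for C6–H over the allylic C4–H, the vinylic C2–H and the arene hydrogens, which the aryl and oxygen stabilisation of the C6 anion and the destabilising aryloxy terminus of the alternative C4 allyl anion should secure, and an alkyllithium is chosen because a lithium dialkylamide is too weak a base for an electron-rich benzyl ether. Preference for the [2,3]- over the [1,2]-shift should follow from the low temperature, the release of medium-ring strain and the formation of an alkoxide.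

Step 7
Reactants: 10 cis-(2S,3S)-2-isopropenyl-5-(2-methyl-1,3-dioxolan-2-yl)-2,3-dihydrobenzofuran-3-ol
Product: 11 trans-(2S,3R)-2-isopropenyl-5-(2-methyl-1,3-dioxolan-2-yl)-2,3-dihydrobenzofuran-3-yl acetate
Conditions: AcOH, PPh3, DIAD, toluene, −20 → 25 °C
Reagents that add atoms: acetic acid, CC(=O)O
Why: Mitsunobu reaction in which acetate displaces the C3 oxyphosphonium group by S_N2 from the face anti to the isopropenyl group, inverting C3 from S to R and leaving C2 untouched, with low temperature and a non-polar solvent chosen to hold back elimination.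

Step 8
Reactants: 11 trans-(2S,3R)-2-isopropenyl-5-(2-methyl-1,3-dioxolan-2-yl)-2,3-dihydrobenzofuran-3-yl acetate
Product: 12 trans-(2S,3R)-5-acetyl-2-isopropenyl-2,3-dihydrobenzofuran-3-yl acetate
Conditions: PPTS (cat.), THF/H2O, 25 °C
Reagents that add atoms: water, O
Why: Mild acid-catalysed ketal hydrolysis, fast here because the para ring oxygen O1 stabilises the oxocarbenium ion, so that the acetate, the isopropenyl group and both stereocentres should be left alone.

Step 9
Reactants: 12 trans-(2S,3R)-5-acetyl-2-isopropenyl-2,3-dihydrobenzofuran-3-yl acetate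
Product: 13 (2S,3R)-5-[(1R)-1-hydroxyethyl]-2-isopropenyl-2,3-dihydrobenzofuran-3-yl acetate
Conditions: RuCl[(R,R)-TsDPEN](p-cymene) (cat.), HCO2H/Et3N (5:2), EtOAc, 25 °C
Reagents that add atoms: none
Why: Noyori asymmetric transfer hydrogenation of an aryl methyl ketone, in which the (R,R)-catalyst sets the (R)-carbinol under catalyst control and, unlike a borane reagent, leaves the 1,1-disubstituted alkene and the acetate alone, while any minor enantiomer carried from step 6 becomes a separable diastereomer here.

Step 10
Reactants: 13 (2S,3R)-5-[(1R)-1-hydroxyethyl]-2-isopropenyl-2,3-dihydrobenzofuran-3-yl acetate; 14 tiglic acid, (E)-2-methylbut-2-enoic acid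
Product: 15 (1R)-1-[(2S,3R)-3-acetoxy-2-isopropenyl-2,3-dihydrobenzofuran-5-yl]ethyl (E)-2-methylbut-2-enoate
Conditions: DCC, DMAP (cat.), CH2Cl2, 0 → 25 °C
Reagents that add atoms: none
Why: Steglich esterification acylates the carbinol oxygen, so the C–O bond and the (R) configuration are retained and the E geometry of tiglic acid is carried over.

Step 11
Reactants: 15 (1R)-1-[(2S,3R)-3-acetoxy-2-isopropenyl-2,3-dihydrobenzofuran-5-yl]ethyl (E)-2-methylbut-2-enoate
Product: 16 (1R)-1-[(2S,3R)-3-acetoxy-2-(3-oxoprop-1-en-2-yl)-2,3-dihydrobenzofuran-5-yl]ethyl (E)-2-methylbut-2-enoate (CNP0294391.1)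
Conditions: SeO2, 1,4-dioxane, 70 °C
Reagents that add atoms: selenium dioxide, O=[Se]=O
Why: Riley allylic oxidation (ene reaction, [2,3]-shift, then further oxidation of the allylic alcohol) should attack the only electron-rich alkene and take its methyl hydrogens, since C2–H is deactivated by the flanking C–O bonds and the tiglate alkene is electron-poor, and no stereocentre is involved.

**Compound list**
1 | methyl 5-acetyl-2-hydroxybenzoate | CC(=O)c1ccc(O)c(C(=O)OC)c1 | starting material
2 | methyl 2-hydroxy-5-(2-methyl-1,3-dioxolan-2-yl)benzoate | COC(=O)c1cc(C2(C)OCCO2)ccc1O | intermediate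
3 | 2-(hydroxymethyl)-4-(2-methyl-1,3-dioxolan-2-yl)phenol | OCc1cc(C2(C)OCCO2)ccc1O | intermediate
4 | 3-chloro-2-(chloromethyl)prop-1-ene | C=C(CCl)CCl | starting material
5 | [2-{[2-(chloromethyl)prop-2-en-1-yl]oxy}-5-(2-methyl-1,3-dioxolan-2-yl)phenyl]methanol | C=C(CCl)COc1ccc(C2(C)OCCO2)cc1CO | intermediate
6 | 3-methylidene-8-(2-methyl-1,3-dioxolan-2-yl)-3,4-dihydro-2H,6H-1,5-benzodioxocine | C=C1COCc2cc(C3(C)OCCO3)ccc2OC1 | intermediate
7 | (Z)-3-methyl-8-(2-methyl-1,3-dioxolan-2-yl)-4H,6H-1,5-benzodioxocine | C/C1=C/Oc2ccc(C3(C)OCCO3)cc2COC1 | intermediate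
8 | (6S)-6-lithio-(Z)-3-methyl-8-(2-methyl-1,3-dioxolan-2-yl)-4H,6H-1,5-benzodioxocine (sparteine-bound) | [Li][C@@H]1OC/C(C)=C\Oc2ccc(C3(C)OCCO3)cc21 | intermediate
9 | lithium (2S,3S)-2-isopropenyl-5-(2-methyl-1,3-dioxolan-2-yl)-2,3-dihydrobenzofuran-3-olate | C=C(C)[C@@H]1Oc2ccc(C3(C)OCCO3)cc2[C@@H]1[O-].[Li+] | intermediate
10 | cis-(2S,3S)-2-isopropenyl-5-(2-methyl-1,3-dioxolan-2-yl)-2,3-dihydrobenzofuran-3-ol | C=C(C)[C@@H]1Oc2ccc(C3(C)OCCO3)cc2[C@@H]1O | intermediate
11 | trans-(2S,3R)-2-isopropenyl-5-(2-methyl-1,3-dioxolan-2-yl)-2,3-dihydrobenzofuran-3-yl acetate | C=C(C)[C@@H]1Oc2ccc(C3(C)OCCO3)cc2[C@H]1OC(C)=O | intermediate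
12 | trans-(2S,3R)-5-acetyl-2-isopropenyl-2,3-dihydrobenzofuran-3-yl acetate | C=C(C)[C@@H]1Oc2ccc(C(C)=O)cc2[C@H]1OC(C)=O | intermediate
13 | (2S,3R)-5-[(1R)-1-hydroxyethyl]-2-isopropenyl-2,3-dihydrobenzofuran-3-yl acetate | C=C(C)[C@@H]1Oc2ccc([C@@H](C)O)cc2[C@H]1OC(C)=O | intermediate
14 | tiglic acid, (E)-2-methylbut-2-enoic acid | C/C=C(\C)C(=O)O | starting material
15 | (1R)-1-[(2S,3R)-3-acetoxy-2-isopropenyl-2,3-dihydrobenzofuran-5-yl]ethyl (E)-2-methylbut-2-enoate | C=C(C)[C@@H]1Oc2ccc([C@@H](C)OC(=O)/C(C)=C/C)cc2[C@H]1OC(C)=O | intermediate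
16 | (1R)-1-[(2S,3R)-3-acetoxy-2-(3-oxoprop-1-en-2-yl)-2,3-dihydrobenzofuran-5-yl]ethyl (E)-2-methylbut-2-enoate | C=C(C=O)[C@@H]1Oc2ccc([C@@H](C)OC(=O)/C(C)=C/C)cc2[C@H]1OC(C)=O | target

Total step count: 11. Longest linear sequence: 11 steps (1 to 16).

**Steps most likely to fail**

**Step 6 (labelled step).**
- What may go wrong:
  - Lithiation may be slow or misdirected to the vinylic or ring positions.
  - The shift may be sluggish, because the carbanion lobe has to turn out of benzylic conjugation toward the arene plane to reach C2.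
  - The [1,2]-shift may intervene.
  - Epimerisation of the benzylic lithium may erode enantioselectivity.
- Fallback: it uses known chemistry, sets out from 3 and comes back at 11. It forms C2–C3 by intermolecular allylboration and O1–C2 by substitution. MnO2 in CH2Cl2 would oxidise the benzylic alcohol of 3 to 2-hydroxy-5-(2-methyl-1,3-dioxolan-2-yl)benzaldehyde F1. TBSCl/imidazole would then give 2-[(tert-butyldimethylsilyl)oxy]-5-(2-methyl-1,3-dioxolan-2-yl)benzaldehyde F2. The next operation is asymmetric γ-chloroallylboration with the (Z)-γ-chloro-β-methylallylborane generated from 3-chloro-2-methylprop-1-ene, LiN(c-C6H11)2 and (−)-Ipc2BOMe (then BF3·OEt2, Et2O, −95 °C, ethanolamine work-up). Through a chair transition state it should give the syn chlorohydrin (1R,2R)-1-{2-[(tert-butyldimethylsilyl)oxy]-5-(2-methyl-1,3-dioxolan-2-yl)phenyl}-2-chloro-3-methylbut-3-en-1-ol F3. Ac2O/pyridine would convert it into (1R,2R)-1-{2-[(tert-butyldimethylsilyl)oxy]-5-(2-methyl-1,3-dioxolan-2-yl)phenyl}-2-chloro-3-methylbut-3-en-1-yl acetate F4. Bu4NF in THF at 0 °C frees the phenoxide, which displaces the allylic chloride in a 5-exo-tet S_N2 reaction with inversion at C2 and so delivers the trans acetate 11 directly.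

**Step 7.**
- What may go wrong: E2 loss of the activated C3 oxygen together with C2–H, which is antiperiplanar to it in the cis series and is both allylic and next to O1. This aromatises ring B and erases both ring stereocentres. Ionisation at the o-alkoxybenzylic C3 would end the same way.
- Fallback: it sets out from 10 and comes back at 11, and it never breaks the C3–O bond. Redox epimerisation of the carbinol with Ru(CO)2Cl(η5-C5Ph5)/KOtBu (both cat.) in toluene at 25 °C is the racemisation half of dynamic kinetic resolutions. It dehydrogenates and rehydrogenates C3 within the coordination sphere of the metal and should enrich the less congested trans-(2S,3R)-2-isopropenyl-5-(2-methyl-1,3-dioxolan-2-yl)-2,3-dihydrobenzofuran-3-ol F5. F5 is separated from remaining 10, which is recycled, and acetylated with retention (Ac2O, pyridine, DMAP) to 11.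

**Step 5.**
- What may go wrong: poor regioselectivity, that is, migration of the double bond toward O5 instead of O1, or incomplete migration of the hindered 1,1-disubstituted alkene.
- Fallback: it sets out from 3 and comes back at 7, and it installs the enol ether with defined position and geometry by C–O coupling. CuI-catalysed addition of MeMgBr to propargyl alcohol followed by I2 would give (Z)-3-iodo-2-methylprop-2-en-1-ol F6. This is silylated (TBSCl, imidazole) to tert-butyl{[(2Z)-3-iodo-2-methylprop-2-en-1-yl]oxy}dimethylsilane F7. Ullmann-type O-vinylation of the phenol of 3 with F7 (CuI, N,N-dimethylglycine, Cs2CO3, dioxane, 90 °C) retains the alkene geometry. It should give [2-{[(1Z)-3-[(tert-butyldimethylsilyl)oxy]-2-methylprop-1-en-1-yl]oxy}-5-(2-methyl-1,3-dioxolan-2-yl)phenyl]methanol F8. MsCl, Et3N and LiCl convert F8 into tert-butyl{[(2Z)-3-[2-(chloromethyl)-4-(2-methyl-1,3-dioxolan-2-yl)phenoxy]-2-methylprop-2-en-1-yl]oxy}dimethylsilane F9. Bu4NF then liberates (2Z)-3-[2-(chloromethyl)-4-(2-methyl-1,3-dioxolan-2-yl)phenoxy]-2-methylprop-2-en-1-ol F10. NaH in THF at high dilution closes the O5–C6 bond by intramolecular Williamson etherification at the benzylic carbon to give 7.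

**Further compounds**
F1 | step 6 | 2-hydroxy-5-(2-methyl-1,3-dioxolan-2-yl)benzaldehyde | O=Cc1cc(C2(C)OCCO2)ccc1O
F2 | step 6 | 2-[(tert-butyldimethylsilyl)oxy]-5-(2-methyl-1,3-dioxolan-2-yl)benzaldehyde | O=Cc1cc(C2(C)OCCO2)ccc1O[Si](C)(C)C(C)(C)C
F3 | step 6 | (1R,2R)-1-{2-[(tert-butyldimethylsilyl)oxy]-5-(2-methyl-1,3-dioxolan-2-yl)phenyl}-2-chloro-3-methylbut-3-en-1-ol | C=C(C)[C@@H](Cl)[C@H](O)c1cc(C2(C)OCCO2)ccc1O[Si](C)(C)C(C)(C)C
F4 | step 6 | (1R,2R)-1-{2-[(tert-butyldimethylsilyl)oxy]-5-(2-methyl-1,3-dioxolan-2-yl)phenyl}-2-chloro-3-methylbut-3-en-1-yl acetate | C=C(C)[C@@H](Cl)[C@H](OC(C)=O)c1cc(C2(C)OCCO2)ccc1O[Si](C)(C)C(C)(C)C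
F5 | step 7 | trans-(2S,3R)-2-isopropenyl-5-(2-methyl-1,3-dioxolan-2-yl)-2,3-dihydrobenzofuran-3-ol | C=C(C)[C@@H]1Oc2ccc(C3(C)OCCO3)cc2[C@H]1O
F6 | step 5 | (Z)-3-iodo-2-methylprop-2-en-1-ol | OC/C(C)=C\I
F7 | step 5 | tert-butyl{[(2Z)-3-iodo-2-methylprop-2-en-1-yl]oxy}dimethylsilane | CC(C)(C)[Si](C)(C)OC/C(C)=C\I
F8 | step 5 | [2-{[(1Z)-3-[(tert-butyldimethylsilyl)oxy]-2-methylprop-1-en-1-yl]oxy}-5-(2-methyl-1,3-dioxolan-2-yl)phenyl]methanol | CC(C)(C)[Si](C)(C)OC/C(C)=C\Oc1ccc(C2(C)OCCO2)cc1CO
F9 | step 5 | tert-butyl{[(2Z)-3-[2-(chloromethyl)-4-(2-methyl-1,3-dioxolan-2-yl)phenoxy]-2-methylprop-2-en-1-yl]oxy}dimethylsilane | CC(C)(C)[Si](C)(C)OC/C(C)=C\Oc1ccc(C2(C)OCCO2)cc1CCl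
F10 | step 5 | (2Z)-3-[2-(chloromethyl)-4-(2-methyl-1,3-dioxolan-2-yl)phenoxy]-2-methylprop-2-en-1-ol | OC/C(C)=C\Oc1ccc(C2(C)OCCO2)cc1CCl
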